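I began with a leftover: the readings give no unreacted substrate, so I took it as what the charge leaves after mono adduct and double product.

| flask | substrate | coupling partner | remark | time |
|---|---|---|---|---|
| ash | 0.11 M | 0.13 M (fed, over 6.0 h) | run made earlier; the fed solution adds 0.20 times the starting volume |  |
| oak | 0.11 M | 0.43 M (fed, over 6.0 h) | run made earlier; the fed solution adds 0.20 times the starting volume |  |
| dawn | 0.11 M | 0.275 M (fed, over 6.0 h) | the fed solution adds 0.20 times the starting volume | 6.0 h |
| noon | 0.11 M | 0.220 M (fed, over 6.0 h) | the fed solution adds 0.20 times the starting volume | 6.0 h |
| summer | 0.11 M | 0.0880 M (fed, over 6.0 h) | the fed solution adds 0.20 times the starting volume | 6.0 h |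

| run | time / h | mono adduct / % | double product / % |
|---|---|---|---|
| ash | 0.250 | 1.1 | 0.4 |
| ash | 0.667 | 2.1 | 0 |
| ash | 1.33 | 10.4 | 0.8 |
| ash | 2.00 | 18.2 | 0.6 |
| ash | 2.50 | 24.4 | 0.7 |
| ash | 3.00 | 28.8 | 2.4 |
| ash | 4.00 | 40.4 | 4.4 |
| oak | 0.333 | 3.1 | 0 |
| oak | 0.500 | 5.4 | 0 |
| oak | 0.833 | 14.2 | 2.0 |
| oak | 1.33 | 28.4 | 0 |
| oak | 2.00 | 43.0 | 9.2 |
| oak | 3.00 | 52.2 | 23.1 |
| oak | 4.00 | 45.0 | 40.3 |

(each reading ± 1 percentage point)

- which of these holds the largest part of the substrate at the end of dawn (substrate / mono adduct / double product)
- which of these holds the largest part of the substrate at the end of noon (substrate / mono adduct / double product)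
- which of these holds the largest part of the substrate at the end of summer (substrate / mono adduct / double product)
- mono adduct at the end of noon, in percent of the substrate charged

- charges are per starting volume, the dose included; the dosed solution carries all of it

I assumed that substrate gives mono adduct, that mono adduct gives double product, and that each step is first order in coupling partner, so c(coupling partner) cancels when the two steps are compared. Mono adduct then rises until its loss catches up with its making, and control changes hands at a fixed value of c(mono adduct)/c(substrate). That value equals the ratio of the two rate constants, the selectivity factor.

My first way was to read it at the top of the oak run, at 3.00 h: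

ratio = 52.2% / 24.7% = 2.11

This reading carries the scatter of its readings, and the top lies between readings well apart in time, so it is an estimate of the crossing ratio.

My second way used another flask and a slower feed. While little substrate has gone, mono adduct is about the substrate used, y, and this gives a rough relation, here for ash at 4.00 h:

y = 44.8%

ratio ≈ y·y / (2 · double product) = 2.28

This is a little higher than the oak value, but it leans on a double product of 4.4% read with a scatter of 1 percentage point, and y is no longer small. I took it as loose support and kept the oak value.

The earlier runs then place the new flasks. Oak at its top had received 0.215 M, close to noon's whole 0.220 M, and noon takes twice as long, so I put noon just past its crossing, with mono adduct leading. Oak at 4.00 h had received 0.287 M, close to dawn's 0.275 M, with mono adduct 45.0% and double product 40.3%. Dawn takes longer, so I gave double product a narrow lead. Ash at 4.00 h had received 0.0867 M, close to summer's 0.0880 M, with mono adduct at 40.4%, less than the leftover substrate of 55.2%, so I left substrate first in summer.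

The forecast named double product for dawn, mono adduct for noon and substrate for summer, and put noon's mono adduct at 49% (45% to 53%), remarking of dawn: “double product leads, but modestly”.

The flasks gave double product for dawn, mono adduct for noon and substrate for summer, with 47.4% of mono adduct in noon.

    coupling partner + mono adduct → double product (k = 0.00110 /M/s)
    double product ⇌ isomer of the product (K = 0.160, k = 8.90 × 10⁻⁵ /s)
    substrate + coupling partner → mono adduct (k = 0.00230 /M/s)

Noon ended at a ratio of 3.61, above the crossing ratio 2.11, and the noon flask read at 10.0 h holds 29.6% of mono adduct, so it was indeed falling. Summer ended at 0.844, below the crossing, and its mono adduct went on from 41.9% to 48.7% by 60.0 h. Noon's mono adduct stood at 47.4% because of the dosing over time together with the time allowed: without the dosing noon holds 30.6%, and left until 60.0 h it holds 4.67%.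

(The readings are simulated with made-up constants; the scatter is artificial.)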